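Count the free catalyst before reckoning anything else in these flasks.

| flask | substrate | catalyst | remark | time |
|---|---|---|---|---|
| oak | 5.0 mM | 0.12 mM | a single well-mixed tank run continuously and read at steady state, 40 s in it on average |  |
| elm | 5.0 mM (fed, over 32.0 s) | 0.12 mM | all but substrate at the start; substrate goes in evenly over 32.0 s, the run ends at 40 s | 40 s |
| cedar | 5.0 mM | 0.12 mM | a closed flask charged with all of it at once and left for 40 s | 40 s |

    substrate + catalyst ⇌ target + catalyst, rate k1*[substrate]*[catalyst] forward; the back reaction follows from the equilibrium constant (K1 = 0.76, k1 = 360 L mol⁻¹ s⁻¹)
    target + catalyst ⇌ isomer of the product + catalyst, rate k2*[catalyst]*[target] forward; the back reaction follows from the equilibrium constant (K2 = 1.5, k2 = 140 L mol⁻¹ s⁻¹)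
    isomer of the product + catalyst ⇌ substrate + catalyst, rate k3*[catalyst]*[isomer of the product] forward; the back reaction follows from the equilibrium constant (k3 = 20 L mol⁻¹ s⁻¹)
    2 catalyst ⇌ resting dimer, settled at all times (K4 = 20000 L mol⁻¹)

- a doubled species enters its step squared and goes two at a time
- the stated concentrations are those of everything mixed, before any reaction; amounts are the same in each set-up
- the feed brings no volume worth counting
- run time (elm): 40 s

* the set-up with the highest amount of target at the outlet or at the end, in percent of the substrate put in ("none" if the first two lie within 2 percentage points) (oak / elm / cedar / none)
* amount of target at the outlet or at the end, in percent of the substrate put in, oak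
* amount of target at the outlet or at the end, in percent of the substrate put in, elm
* amount of target at the outlet or at the end, in percent of the substrate put in, cedar

Let f be the free catalyst; the resting dimer is its resting state. Each dimer holds two catalyst units, so the balance reads f plus 2K f² equals the charge, with K the dimer constant. This gives f = 0.0437 mM, or 36.4% of the charge. The cycle does not consume catalyst, so f stays constant and each step is pseudo-first-order.

On f, the first step runs forward at a = 0.0157 s⁻¹ and back at b = 0.0207 s⁻¹. The second step drains target at d = 0.00612 s⁻¹, which is small beside them and can be computed as a correction. The reckoning drops the third step, whose forward constant 20 L mol⁻¹ s⁻¹ and back constant 22.8 L mol⁻¹ s⁻¹ both stand below the 360 L mol⁻¹ s⁻¹ of the first, and drops the return from the isomer of the product to target. The quantity to carry is T, the relaxation time of the first step on free catalyst, the reciprocal of a plus b: 27.5 s.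

With the drain, the rates become a fast 0.0401 s⁻¹ and a slow 0.00240 s⁻¹. With f constant the reckoning is linear, so target in elm is the closed curve averaged over the feed.

The reckoning is a small table of target, with one row per flask and two columns, without drain and with drain:

- Cedar: 33.1% and 29.5%.
- Oak: 25.6% and 22.0%.
- Elm: 24.1% and 22.3%.

Down the first column, cedar stands highest. Across the rows, the drain costs cedar 3.6 percentage points, oak 3.6 points and elm 1.8 points. Down the second column, cedar still leads, by 7.2 points, which is wider than the margin.

The forecast names cedar, with 22.1% for oak, 22.2% for elm and 29.3% for cedar, on the ground that “the tank's residence-time spread and the late feed both leave more material unconverted”. Its figures differ from the reckoning in the first decimal.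

The simulation gives cedar, with 22.1% in oak, 22.2% in elm and 29.3% in cedar. Cedar's 40 s amount to 1.45 relaxation times, over which the first step ran as substrate fell to 63.6% of the charge, and the isomer of the product reached 7.09%. Left to 400 s, which is 14.5 relaxation times, cedar held less target, at 26.9%.

(The numbers of this flask are assumed; what happens was integrated by code.)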